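**Retrosynthetic overview**
- The target is traced back to a 7‑O‑benzyl, 3'‑O‑silyl flavone: the silyl ether is cleaved last, the sulfate is put on the freed 7‑OH just before, and the chelated 5‑OH is left unprotected throughout.
- The strategy rests on ring C, the pyranone O1–C2–C3–C4–C4a–C8a. Its carbonyl carbon C4 is a one‑carbon bridge between C4a of ring A and the C3–C2–aryl unit, so it can be supplied as CO.
- Key disconnection: C4a–C4, C4–C3 and O1–C2 are made in one palladium‑catalysed carbonylative annulation of a 2‑iodoresorcinol, CO and an aryl acetylene.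
- The iodoresorcinol comes from phloroglucinol (bis‑MOM ether, benzyl ether, directed lithiation/iodination, MOM removal). The aryl acetylene comes from isovanillin (Ohira–Bestmann homologation, silylation).
- Ring order: rings A and B are bought as arenes; ring C is the only ring formed, in step 7.

Key step: step 7

Assumption: the target is drawn as the free hydrogen sulfate; sulfate‑bearing intermediates are handled as pyridinium or ammonium salts, and the acid form is liberated only at the end on a cold acidic ion‑exchange resin.

**Route**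

Step 1
Reactants: 1 phloroglucinol
Product: 2 3,5-bis(methoxymethoxy)phenol
Conditions: MOMCl (2.1 equiv), iPr2NEt (2.5 equiv), DMF, 0 °C to rt; chromatography
Reagents that add atoms: chloromethyl methyl ether (MOMCl), COCCl
Why: Williamson‑type O‑alkylation of the phenol by the hard electrophile MOMCl, which with about two equivalents should make the bis‑ether the main component of a statistical mixture separable from the mono‑ and tris‑ethers.

Step 2
Reactants: 2 3,5-bis(methoxymethoxy)phenol
Product: 3 1-(benzyloxy)-3,5-bis(methoxymethoxy)benzene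
Conditions: BnBr (1.2 equiv), K2CO3, DMF, rt
Reagents that add atoms: benzyl bromide, BrCc1ccccc1
Why: Williamson ether synthesis on the single remaining phenol, which should proceed cleanly at oxygen with carbonate in DMF.

Step 3
Reactants: 3 1-(benzyloxy)-3,5-bis(methoxymethoxy)benzene
Product: 5 5-(benzyloxy)-2-iodo-1,3-bis(methoxymethoxy)benzene, via aryllithium 4 (not isolated)
Conditions: n-BuLi (1.1 equiv), THF, −20 to 0 °C, 1 h; then I2, THF, −78 °C to rt; aq. Na2S2O3
Reagents that add atoms: iodine, II
Why: Directed ortho‑metalation, in which the two MOM ethers chelate lithium and acidify the CH between them more than the CH beside the weaker‑directing benzyl ether, followed by trapping of the aryllithium with iodine.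

Step 4
Reactants: 5 5-(benzyloxy)-2-iodo-1,3-bis(methoxymethoxy)benzene
Product: 6 5-(benzyloxy)-2-iodobenzene-1,3-diol
Conditions: HCl (1.25 M in MeOH), rt to 40 °C, dark
Reagents that add atoms: none
Why: Acid‑catalysed acetal methanolysis should remove both aryl MOM ethers under conditions mild enough to leave the benzyl ether and the aryl iodide untouched.

Step 5
Reactants: 7 isovanillin
Product: 8 5-ethynyl-2-methoxyphenol
Conditions: dimethyl (1-diazo-2-oxopropyl)phosphonate (1.3 equiv), K2CO3 (3 equiv), MeOH, 0 °C to rt; aq. NH4Cl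
Reagents that add atoms: dimethyl (1-diazo-2-oxopropyl)phosphonate (Ohira–Bestmann reagent), COP(=O)(OC)C(=[N+]=[N-])C(C)=O
Why: Seyferth–Gilbert homologation in the Ohira–Bestmann version, in which the diazomethylphosphonate anion released by methanolysis olefinates the aldehyde and the diazoalkene loses N2 with a 1,2‑hydride shift to give the terminal alkyne; the phenoxide is meta to the aldehyde and does not deactivate it by conjugation.

Step 6
Reactants: 8 5-ethynyl-2-methoxyphenol
Product: 9 (5-ethynyl-2-methoxyphenoxy)triisopropylsilane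
Conditions: TIPSCl (1.2 equiv), imidazole (2.5 equiv), DMF, rt
Reagents that add atoms: chlorotriisopropylsilane, CC(C)[Si](Cl)(C(C)C)C(C)C
Why: Imidazole‑promoted silylation of the phenol, placed after the homologation so that the aryl silyl ether never meets K2CO3 in MeOH.

Step 7
Reactants: 6 5-(benzyloxy)-2-iodobenzene-1,3-diol; 9 (5-ethynyl-2-methoxyphenoxy)triisopropylsilane (1.3 equiv); 10 carbon monoxide
Product: 13 7-(benzyloxy)-5-hydroxy-2-[4-methoxy-3-(triisopropylsilyloxy)phenyl]chromen-4-one, via ynone 11 (not isolated), via enaminone 12 (not isolated)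
Conditions: PdCl2(PPh3)2 (5 mol %), CO (20 atm), degassed Et2NH as solvent, 110 °C, autoclave
Reagents that add atoms: none
Why: PdCl2(PPh3)2 is reduced in the flask to zerovalent palladium, which adds oxidatively to the aryl iodide of 6; migratory insertion of CO gives an aroyl palladium iodide, which takes up the amine‑generated acetylide of 9 and reductively eliminates ynone 11, so forming C4a–C4 and C4–C3. Conjugate addition of Et2NH to 11 gives enaminone 12, whose C2 is attacked by an ortho hydroxyl in a 6‑endo‑trig oxa‑Michael step, and expulsion of Et2NH forms O1–C2 and the pyranone. The closest known reaction type is the palladium‑catalysed carbonylative Sonogashira coupling and cyclization of ortho‑iodophenols with terminal alkynes in a secondary amine, an established flavone synthesis. No stereocenter is formed. The step needs the six‑membered flavone in place of the five‑membered aurone from 5‑exo closure, and carbonylation in place of direct alkynylation; the enaminone makes C2 the electrophilic carbon offered to the phenol, and the CO pressure keeps the aroyl palladium populated. Because 6 is symmetric about its C–I axis, closure through either hydroxyl leads to one and the same flavone, the hydroxyl left over becomes the chelated 5‑OH, and the benzyl ether marks O7.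

Step 8
Reactants: 13 7-(benzyloxy)-5-hydroxy-2-[4-methoxy-3-(triisopropylsilyloxy)phenyl]chromen-4-one
Product: 14 5,7-dihydroxy-2-[4-methoxy-3-(triisopropylsilyloxy)phenyl]chromen-4-one
Conditions: H2 (1 atm), Pd/C (10 wt % palladium on carbon), EtOAc/THF, rt
Reagents that add atoms: none
Why: Hydrogenolysis of the aryl benzyl ether over palladium on carbon, under which the conjugated C2=C3 bond of the flavone and the hindered aryl silyl ether should survive at balloon pressure in an aprotic solvent.

Step 9
Reactants: 14 5,7-dihydroxy-2-[4-methoxy-3-(triisopropylsilyloxy)phenyl]chromen-4-one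
Product: 15 pyridinium 5-hydroxy-2-[4-methoxy-3-(triisopropylsilyloxy)phenyl]-4-oxo-4H-chromen-7-yl sulfate
Conditions: SO3·pyridine (2.5 equiv), pyridine, rt to 40 °C; MeOH quench; Sephadex LH-20
Reagents that add atoms: sulfur trioxide–pyridine complex, O=S(=O)([O-])[n+]1ccccc1
Why: O‑sulfonation of a phenol by SO3·pyridine, which should take place only at the 7‑OH because the 5‑OH is deactivated by its hydrogen bond to the C4 carbonyl and the 3'‑oxygen is silylated.

Step 10
Reactants: 15 pyridinium 5-hydroxy-2-[4-methoxy-3-(triisopropylsilyloxy)phenyl]-4-oxo-4H-chromen-7-yl sulfate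
Product: 17 5-hydroxy-2-(3-hydroxy-4-methoxyphenyl)-4-oxo-4H-chromen-7-yl hydrogen sulfate (luteolin 4'-methyl ether 7-sulfate), via ammonium salt 16 (not isolated)
Conditions: NH4F (5 equiv), MeOH, rt to 40 °C; then Dowex 50WX8 (H+ form), H2O/MeOH, 0 °C, freeze‑drying
Reagents that add atoms: none
Why: Fluoride‑induced cleavage of the aryl silyl ether, driven by Si–F bond formation, under near‑neutral conditions that should leave the aryl sulfate monoester intact, followed by cation exchange to the acid form.

**Compound list**
1 | phloroglucinol | Oc1cc(O)cc(O)c1 | starting material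
2 | 3,5-bis(methoxymethoxy)phenol | COCOc1cc(O)cc(OCOC)c1 | intermediate
3 | 1-(benzyloxy)-3,5-bis(methoxymethoxy)benzene | COCOc1cc(OCOC)cc(OCc2ccccc2)c1 | intermediate
4 | [4-(benzyloxy)-2,6-bis(methoxymethoxy)phenyl]lithium (formed in the flask, not isolated) | [Li]c1c(OCOC)cc(OCc2ccccc2)cc1OCOC | intermediate
5 | 5-(benzyloxy)-2-iodo-1,3-bis(methoxymethoxy)benzene | COCOc1cc(OCc2ccccc2)cc(OCOC)c1I | intermediate
6 | 5-(benzyloxy)-2-iodobenzene-1,3-diol | Oc1cc(OCc2ccccc2)cc(O)c1I | intermediate
7 | isovanillin (3-hydroxy-4-methoxybenzaldehyde) | COc1ccc(C=O)cc1O | starting material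
8 | 5-ethynyl-2-methoxyphenol | C#Cc1ccc(OC)c(O)c1 | intermediate
9 | (5-ethynyl-2-methoxyphenoxy)triisopropylsilane | C#Cc1ccc(OC)c(O[Si](C(C)C)(C(C)C)C(C)C)c1 | intermediate
10 | carbon monoxide | [C-]#[O+] | starting material
11 | 1-[4-(benzyloxy)-2,6-dihydroxyphenyl]-3-[4-methoxy-3-(triisopropylsilyloxy)phenyl]prop-2-yn-1-one (formed in the flask, not isolated) | COc1ccc(C#CC(=O)c2c(O)cc(OCc3ccccc3)cc2O)cc1O[Si](C(C)C)(C(C)C)C(C)C | intermediate
12 | 1-[4-(benzyloxy)-2,6-dihydroxyphenyl]-3-(diethylamino)-3-[4-methoxy-3-(triisopropylsilyloxy)phenyl]prop-2-en-1-one, alkene geometry not fixed and without consequence (formed in the flask, not isolated) | CCN(CC)C(=CC(=O)c1c(O)cc(OCc2ccccc2)cc1O)c1ccc(OC)c(O[Si](C(C)C)(C(C)C)C(C)C)c1 | intermediate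
13 | 7-(benzyloxy)-5-hydroxy-2-[4-methoxy-3-(triisopropylsilyloxy)phenyl]chromen-4-one | COc1ccc(-c2cc(=O)c3c(O)cc(OCc4ccccc4)cc3o2)cc1O[Si](C(C)C)(C(C)C)C(C)C | intermediate
14 | 5,7-dihydroxy-2-[4-methoxy-3-(triisopropylsilyloxy)phenyl]chromen-4-one | COc1ccc(-c2cc(=O)c3c(O)cc(O)cc3o2)cc1O[Si](C(C)C)(C(C)C)C(C)C | intermediate
15 | pyridinium 5-hydroxy-2-[4-methoxy-3-(triisopropylsilyloxy)phenyl]-4-oxo-4H-chromen-7-yl sulfate | COc1ccc(-c2cc(=O)c3c(O)cc(OS(=O)(=O)[O-])cc3o2)cc1O[Si](C(C)C)(C(C)C)C(C)C.c1cc[nH+]cc1 | intermediate
16 | ammonium 5-hydroxy-2-(3-hydroxy-4-methoxyphenyl)-4-oxo-4H-chromen-7-yl sulfate (formed in the flask, not isolated) | COc1ccc(-c2cc(=O)c3c(O)cc(OS(=O)(=O)[O-])cc3o2)cc1O.[NH4+] | intermediate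
17 | luteolin 4'-methyl ether 7-sulfate, 5-hydroxy-2-(3-hydroxy-4-methoxyphenyl)-4-oxo-4H-chromen-7-yl hydrogen sulfate | COc1ccc(-c2cc(=O)c3c(O)cc(OS(=O)(=O)O)cc3o2)cc1O | target

**Step count**
Total: 10 steps. Longest linear sequence: 8 steps (steps 1–4 and 7–10, from phloroglucinol); the isovanillin branch is 2 steps before the convergence.

**Steps most likely to fail, with fallbacks**

Step 7 (carbonylative annulation). Several processes could erode it:
- slow oxidative addition to the electron‑rich, doubly ortho‑substituted iodide;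
- capture of the aroyl palladium by diethylamine or by a phenoxide before the acetylide arrives;
- CO‑free alkynylation followed by closure to a benzofuran;
- 5‑exo closure of the ynone, or partial loss of the silyl ether in hot amine.

The fallback builds the same ynone without palladium or CO and sets out from 3 and 9. Lithiation of 3 as in step 3 gives 4, which is quenched with DMF to give 4-(benzyloxy)-2,6-bis(methoxymethoxy)benzaldehyde F1. Alkyne 9 is deprotonated with n-BuLi in THF at −78 °C to its lithium acetylide F2, which adds to F1 to give racemic 1-[4-(benzyloxy)-2,6-bis(methoxymethoxy)phenyl]-3-[4-methoxy-3-(triisopropylsilyloxy)phenyl]prop-2-yn-1-ol F3. Oxidation with MnO2 in CH2Cl2 gives 1-[4-(benzyloxy)-2,6-bis(methoxymethoxy)phenyl]-3-[4-methoxy-3-(triisopropylsilyloxy)phenyl]prop-2-yn-1-one F4. Brief treatment with HCl in MeOH/THF removes the two MOM groups to give 11, and warming the crude material with Et2NH in EtOH should close ring C through 12. The fallback comes back to the route at 13.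

Step 3 (lithiation/iodination). Deprotonation could occur at the benzylic CH2 of the benzyl ether, with subsequent Wittig rearrangement, or at the ring position between a MOM ether and the benzyl ether; either would lower or misplace the iodination. The fallback replaces the anionic route by electrophilic substitution and sets out from 3. Methanolysis with HCl in MeOH gives 5-(benzyloxy)benzene-1,3-diol F5. Iodination with I2 and NaHCO3 in THF/H2O at 0 °C is expected to go to the position flanked by the two hydroxyls, as it does for resorcinol and its 5‑substituted analogues. The fallback comes back to the route at 6, bypassing 4 and 5.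

Step 9 (sulfation). Conversion could stall, sulfation could spill over to the chelated 5‑OH when forced, and material could be lost while separating the polar pyridinium salt from excess reagent. The fallback installs the sulfate as a neutral, chromatographable diester and sets out from 14. Treatment with 2,2,2-trichloroethyl chlorosulfate, Et3N and DMAP in THF gives 5-hydroxy-2-[4-methoxy-3-(triisopropylsilyloxy)phenyl]-4-oxo-4H-chromen-7-yl 2,2,2-trichloroethyl sulfate F6. Reductive removal of the trichloroethyl group with zinc dust and HCO2NH4 in MeOH gives ammonium 5-hydroxy-2-[4-methoxy-3-(triisopropylsilyloxy)phenyl]-4-oxo-4H-chromen-7-yl sulfate F7. Desilylation with NH4F in MeOH then gives 16, where the fallback comes back to the route; resin passage as in step 10 gives 17.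

**Further compounds**
F1 | step 7 | 4-(benzyloxy)-2,6-bis(methoxymethoxy)benzaldehyde | COCOc1cc(OCc2ccccc2)cc(OCOC)c1C=O
F2 | step 7 | lithium acetylide of 9, {[4-methoxy-3-(triisopropylsilyloxy)phenyl]ethynyl}lithium | [Li]C#Cc1ccc(OC)c(O[Si](C(C)C)(C(C)C)C(C)C)c1
F3 | step 7 | racemic 1-[4-(benzyloxy)-2,6-bis(methoxymethoxy)phenyl]-3-[4-methoxy-3-(triisopropylsilyloxy)phenyl]prop-2-yn-1-ol | COCOc1cc(OCc2ccccc2)cc(OCOC)c1C(O)C#Cc1ccc(OC)c(O[Si](C(C)C)(C(C)C)C(C)C)c1
F4 | step 7 | 1-[4-(benzyloxy)-2,6-bis(methoxymethoxy)phenyl]-3-[4-methoxy-3-(triisopropylsilyloxy)phenyl]prop-2-yn-1-one | COCOc1cc(OCc2ccccc2)cc(OCOC)c1C(=O)C#Cc1ccc(OC)c(O[Si](C(C)C)(C(C)C)C(C)C)c1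
F5 | step 3 | 5-(benzyloxy)benzene-1,3-diol | Oc1cc(O)cc(OCc2ccccc2)c1
F6 | step 9 | 5-hydroxy-2-[4-methoxy-3-(triisopropylsilyloxy)phenyl]-4-oxo-4H-chromen-7-yl 2,2,2-trichloroethyl sulfate | COc1ccc(-c2cc(=O)c3c(O)cc(OS(=O)(=O)OCC(Cl)(Cl)Cl)cc3o2)cc1O[Si](C(C)C)(C(C)C)C(C)C
F7 | step 9 | ammonium 5-hydroxy-2-[4-methoxy-3-(triisopropylsilyloxy)phenyl]-4-oxo-4H-chromen-7-yl sulfate | COc1ccc(-c2cc(=O)c3c(O)cc(OS(=O)(=O)[O-])cc3o2)cc1O[Si](C(C)C)(C(C)C)C(C)C.[NH4+]
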